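A direct plan would arylate a ready-made bromophenol: 1,2,4,5-tetrabromobenzene A1 would go by Br/Mg exchange, borylation and oxidation to 2,4,5-tribromophenol A2, and 1-bromo-2-iodobenzene A3 would be oxidised by peracetic acid to 1-bromo-2-(diacetoxy-λ3-iodanyl)benzene A4.
A2 and A4 would be joined by attack of the trivalent iodine on the free ortho carbon of A2 and a shift of the 2-bromophenyl group from iodine to oxygen, to give 1,2,5-tribromo-4-(2-bromophenoxy)-3-iodobenzene A5; a second exchange–borylation–oxidation on A5 would turn its C–I bond into C–OH.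
First weak point, the iodonium-mediated O-arylation: trivalent iodine would have to attack the one free ortho carbon of a ring deactivated by three bromines, and an unactivated aryl group would then have to shift; the whole plan would rest on this untested sequence.
Second weak point, the late I/Mg exchange: the aryl-magnesium would sit between C–Br and C–OAr in a molecule with four C–Br bonds, so loss of magnesium halide to an aryne and Br/Mg scrambling would threaten the nearly finished skeleton.
Third weak point, the oxygen traffic: the exchange–borylation–oxidation sequence would be run twice and the C–I bond of A5 made only to be destroyed, so much of the plan would build nothing of the skeleton.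

**Retrosynthetic overview**
Ring A (phenol ring: C1 OH, C2 Br, C3 Br, C4 H, C5 Br, C6 O-aryl; ring B = 2-bromophenyl) is read as a 1,4-oxygen-bridged arene: C1–C4 with the Br pair on C2/C3 and the phenol oxygen are C2v-symmetric 3,4-dibromofuran, and C5/C6 are an alkyne unit.
Key cuts: C1–C6 and C4–C5 by a [4+2] cycloaddition that closes the carbocycle, then the O–C4 bond of the bridge by an aromatising opening that turns the furan oxygen into the C1 hydroxyl.
Order: ring B is bought as 2-bromophenol; the ether O–C6 bond is made on the ring A side as an enol ether by vinylic substitution on the cycloadduct; the activating ester at C5 is exchanged for bromine; ring A itself forms last.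
The design needs no aryl–O coupling on a deactivated phenol, no halogen/metal exchange among C–Br bonds and no borylation–oxidation; positions are fixed by the symmetry of the furan and by the aryloxy donor that steers the bridge opening.

Key step: step 5

Remark: the target is achiral; the bicyclic intermediates are racemic (one enantiomer drawn), their two bridgehead stereocenters vanish on aromatisation, and the locants used in the steps are those of the 7-oxabicyclo[2.2.1]heptadiene names, not those of ring A.

Step 1
Reactants: 1 methyl propiolate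
Product: 2 methyl 3-bromopropiolate
Conditions: NBS (1.1 equiv), AgNO3 (0.1 equiv), acetone, rt, 2 h
Reagents that add atoms: N-bromosuccinimide O=C1CCC(=O)N1Br
Why: Silver-catalysed electrophilic bromination of a terminal alkyne (silver acetylide plus NBS) is the standard preparation of 3-halopropiolates.

Step 2
Reactants: 2 methyl 3-bromopropiolate; 3 3,4-dibromofuran
Product: 4 methyl 3,5,6-tribromo-7-oxabicyclo[2.2.1]hepta-2,5-diene-2-carboxylate (racemic)
Conditions: 3 (1.5 equiv), toluene (2 M), 85 °C, sealed tube, 36 h
Reagents that add atoms: none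
Why: A normal-demand Diels–Alder reaction of a furan with a 3-bromopropiolate, an established pairing, should close the six-membered carbocycle (the future C1–C6 and C4–C5 bonds of ring A) as a single constitutional isomer because 3 is C2v-symmetric, the two bridgehead stereocenters arising as a racemate that step 5 erases.

Step 3
Reactants: 4 methyl 3,5,6-tribromo-7-oxabicyclo[2.2.1]hepta-2,5-diene-2-carboxylate; 5 2-bromophenol
Product: 6 methyl 5,6-dibromo-3-(2-bromophenoxy)-7-oxabicyclo[2.2.1]hepta-2,5-diene-2-carboxylate (racemic)
Conditions: 5 (1.05 equiv), K2CO3 (1.2 equiv), MeCN, 0 °C to rt, 3 h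
Reagents that add atoms: none
Why: In a nucleophilic vinylic substitution by addition–elimination the phenoxide should add to C3 of the strained β-bromoacrylate and the ester enolate expel bromide, which makes the O–C6 bond of the diaryl ether on the ring A side while the unactivated vinylic and aryl C–Br bonds stay inert.

Step 4
Reactants: 6 methyl 5,6-dibromo-3-(2-bromophenoxy)-7-oxabicyclo[2.2.1]hepta-2,5-diene-2-carboxylate
Product: 8 2,5,6-tribromo-3-(2-bromophenoxy)-7-oxabicyclo[2.2.1]hepta-2,5-diene, via lithium carboxylate 7 (not isolated)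
Conditions: LiOH·H2O (1.1 equiv), THF/H2O 4:1, 0 °C, 2 h; then NBS (1.05 equiv), MeCN, 0 °C, dark, 1 h
Reagents that add atoms: N-bromosuccinimide O=C1CCC(=O)N1Br (the Br at C2 of 8); lithium hydroxide [Li+].[OH-] (Li and one O of 7 only)
Why: Saponification followed by Hunsdiecker-type ionic bromodecarboxylation with NBS should work because Br+ attacks C2, the carboxylate-bearing β-carbon of the aryl enol ether and the most nucleophilic site, and the resulting oxocarbenium ion loses CO2 to restore the C2=C3 bond now carrying bromine.

Step 5
Reactants: 8 2,5,6-tribromo-3-(2-bromophenoxy)-7-oxabicyclo[2.2.1]hepta-2,5-diene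
Product: 10 2,3,5-tribromo-6-(2-bromophenoxy)phenol, via O-BF3 cyclohexadienyl cation 9 (not isolated)
Conditions: BF3·OEt2 (0.3 equiv), CH2Cl2, −40 to 0 °C, 1 h; aq NaHCO3
Reagents that add atoms: boron trifluoride FB(F)F (BF3 of 9 only)
Why: BF3 should bind the bridging oxygen, the most basic site, and the C1–O bond of the bicycle should ionise to the cyclohexadienyl cation 9, whose charge sits on C1, C3 and C5; loss of the proton from C4 then aromatises. The closest known reaction type is the acid-catalysed isomerisation of 7-oxanorbornadienes (1,4-epoxy-1,4-dihydroarenes) to phenols. No ring is closed here: the oxygen bridge opens, the carbocycle closed in step 2 becomes ring A, the furan oxygen becomes the phenol oxygen, and both bridgehead stereocenters are erased, so no stereocontrol is needed. The selectivity needed is the choice of bridgehead C–O bond: only ionisation at C1 places positive charge on C3, where the lone pair of the 2-bromophenoxy oxygen stabilises it, whereas ionisation at C4 would place charge only on bromine-bearing carbons, so the hydroxyl should stay on C4, next to the aryloxy carbon, as the target requires. A catalytic, anhydrous Lewis acid at low temperature is chosen to avoid hydrolysis of the bromo enol ether and cycloreversion. Without base or heat the product cannot close to a dibenzo-p-dioxin.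

**Compound list**
1 | methyl propiolate | COC(=O)C#C | starting material
2 | methyl 3-bromopropiolate | COC(=O)C#CBr | intermediate
3 | 3,4-dibromofuran | Brc1cocc1Br | starting material
4 | methyl 3,5,6-tribromo-7-oxabicyclo[2.2.1]hepta-2,5-diene-2-carboxylate (racemic, one enantiomer drawn) | COC(=O)C1=C(Br)[C@@H]2O[C@H]1C(Br)=C2Br | intermediate
5 | 2-bromophenol | Oc1ccccc1Br | starting material
6 | methyl 5,6-dibromo-3-(2-bromophenoxy)-7-oxabicyclo[2.2.1]hepta-2,5-diene-2-carboxylate (racemic, one enantiomer drawn) | COC(=O)C1=C(Oc3ccccc3Br)[C@@H]2O[C@H]1C(Br)=C2Br | intermediate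
7 | lithium 5,6-dibromo-3-(2-bromophenoxy)-7-oxabicyclo[2.2.1]hepta-2,5-diene-2-carboxylate (racemic, not isolated) | [Li+].[O-]C(=O)C1=C(Oc3ccccc3Br)[C@@H]2O[C@H]1C(Br)=C2Br | intermediate
8 | 2,5,6-tribromo-3-(2-bromophenoxy)-7-oxabicyclo[2.2.1]hepta-2,5-diene (racemic, one enantiomer drawn) | BrC1=C(Oc3ccccc3Br)[C@@H]2O[C@H]1C(Br)=C2Br | intermediate
9 | O-BF3 cyclohexadienyl cation: 2,3,5-tribromo-6-(2-bromophenoxy)-1-(trifluoroboranuidyloxy)cyclohexa-2,5-dien-4-ylium zwitterion (racemic, not isolated) | F[B-](F)(F)O[C@H]1C(Oc2ccccc2Br)=C(Br)[CH+]C(Br)=C1Br | intermediate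
10 | 2,3,5-tribromo-6-(2-bromophenoxy)phenol (achiral) | Oc1c(Br)c(Br)cc(Br)c1Oc1ccccc1Br | target

**Step count and risks**
Total step count: 5. Longest linear sequence: 5 steps (1 → 2 → 4 → 6 → 8 → 10).

Steps most likely to fail:

Step 5. The bridge may ionise at the wrong bridgehead, or the bromo enol ether may be protonated and cleaved, or cycloreversion may occur before the bridge opens. The fallback takes ring A from the arene pool and uses the same C2v symmetry; it sets out from 2-bromophenol 5 and comes back at the target 10. 2,3,5,6-Tetrabromobenzaldehyde F1 (from the tetrabromobenzene A1 by LiN(iPr)2 at −78 °C and DMF) would react with 5 (K2CO3, DMF, 80 °C) by aldehyde-activated SNAr at either of its two equivalent ortho C–Br bonds to give 2,3,5-tribromo-6-(2-bromophenoxy)benzaldehyde F2. Baeyer–Villiger oxidation (mCPBA, CH2Cl2) would give 2,3,5-tribromo-6-(2-bromophenoxy)phenyl formate F3, and KHCO3 in MeOH at rt would release 10.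

Step 4. Hydroxide may attack C3 and expel the aryloxide by conjugate addition–elimination faster than it cleaves the ester. The fallback carries the carboxyl group as a fluoride-labile ester; it sets out from 3,4-dibromofuran 3 and comes back at 8. The known ester 2-(trimethylsilyl)ethyl propiolate F4 would be brominated as in step 1 to 2-(trimethylsilyl)ethyl 3-bromopropiolate F5 and added to 3 as in step 2 to give 2-(trimethylsilyl)ethyl 3,5,6-tribromo-7-oxabicyclo[2.2.1]hepta-2,5-diene-2-carboxylate F6. Substitution with 5 as in step 3 would give 2-(trimethylsilyl)ethyl 5,6-dibromo-3-(2-bromophenoxy)-7-oxabicyclo[2.2.1]hepta-2,5-diene-2-carboxylate F7. Bu4NF in THF at 0 °C would then free tetrabutylammonium 5,6-dibromo-3-(2-bromophenoxy)-7-oxabicyclo[2.2.1]hepta-2,5-diene-2-carboxylate F8 without any oxygen nucleophile, and NBS would convert it into 8.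

Step 2. The halogen-deactivated furan may add too slowly, so that cycloreversion and decomposition of 2 win at the temperature needed. The fallback replaces the alkyne by a doubly activated alkene that should react near rt; it sets out from 3 and comes back at 6. Methyl (Z)-3-bromo-3-nitroacrylate F9, a known type of dienophile, and 3 would give methyl 3,5,6-tribromo-3-nitro-7-oxabicyclo[2.2.1]hept-5-ene-2-carboxylate F10 (mixture of diastereomers). K2CO3 would remove HBr to give methyl 5,6-dibromo-3-nitro-7-oxabicyclo[2.2.1]hepta-2,5-diene-2-carboxylate F11, and 5 with K2CO3 would displace nitrite by addition–elimination to give 6. If HNO2 were lost instead, the product would be 4 itself, which also leads to 6.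

**Further compounds**
F1 | step 5 | 2,3,5,6-tetrabromobenzaldehyde | O=Cc1c(Br)c(Br)cc(Br)c1Br
F2 | step 5 | 2,3,5-tribromo-6-(2-bromophenoxy)benzaldehyde | O=Cc1c(Br)c(Br)cc(Br)c1Oc1ccccc1Br
F3 | step 5 | 2,3,5-tribromo-6-(2-bromophenoxy)phenyl formate | O=COc1c(Br)c(Br)cc(Br)c1Oc1ccccc1Br
F4 | step 4 | 2-(trimethylsilyl)ethyl propiolate | C#CC(=O)OCC[Si](C)(C)C
F5 | step 4 | 2-(trimethylsilyl)ethyl 3-bromopropiolate | BrC#CC(=O)OCC[Si](C)(C)C
F6 | step 4 | 2-(trimethylsilyl)ethyl 3,5,6-tribromo-7-oxabicyclo[2.2.1]hepta-2,5-diene-2-carboxylate (racemic) | C[Si](C)(C)CCOC(=O)C1=C(Br)[C@@H]2O[C@H]1C(Br)=C2Br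
F7 | step 4 | 2-(trimethylsilyl)ethyl 5,6-dibromo-3-(2-bromophenoxy)-7-oxabicyclo[2.2.1]hepta-2,5-diene-2-carboxylate (racemic) | C[Si](C)(C)CCOC(=O)C1=C(Oc3ccccc3Br)[C@@H]2O[C@H]1C(Br)=C2Br
F8 | step 4 | tetrabutylammonium 5,6-dibromo-3-(2-bromophenoxy)-7-oxabicyclo[2.2.1]hepta-2,5-diene-2-carboxylate (racemic) | CCCC[N+](CCCC)(CCCC)CCCC.[O-]C(=O)C1=C(Oc3ccccc3Br)[C@@H]2O[C@H]1C(Br)=C2Br
F9 | step 2 | methyl (Z)-3-bromo-3-nitroacrylate | COC(=O)/C=C(\Br)[N+](=O)[O-]
F10 | step 2 | methyl 3,5,6-tribromo-3-nitro-7-oxabicyclo[2.2.1]hept-5-ene-2-carboxylate (mixture of diastereomers, racemic) | COC(=O)C1C2OC(C(Br)=C2Br)C1(Br)[N+](=O)[O-]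
F11 | step 2 | methyl 5,6-dibromo-3-nitro-7-oxabicyclo[2.2.1]hepta-2,5-diene-2-carboxylate (racemic) | COC(=O)C1=C([N+](=O)[O-])[C@@H]2O[C@H]1C(Br)=C2Br
A1 | direct plan | 1,2,4,5-tetrabromobenzene | Brc1cc(Br)c(Br)cc1Br
A2 | direct plan | 2,4,5-tribromophenol | Oc1cc(Br)c(Br)cc1Br
A3 | direct plan | 1-bromo-2-iodobenzene | Brc1ccccc1I
A4 | direct plan | 1-bromo-2-(diacetoxy-λ3-iodanyl)benzene | CC(=O)OI(OC(C)=O)c1ccccc1Br
A5 | direct plan | 1,2,5-tribromo-4-(2-bromophenoxy)-3-iodobenzene | Brc1ccccc1Oc1c(Br)cc(Br)c(Br)c1I
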